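(The readings come from a simulation from invented constants; noise was put on by code.)

The number to watch is 2.50: the partner that two-per-bis-adduct conversion of the whole starting material takes, as a fraction of the partner charged. So the partner is the limiting reagent.

| flask | starting material | partner | remark | time |
|---|---|---|---|---|
| spring | 0.20 M | 0.16 M | run made earlier |  |
| winter | 0.20 M | 0.24 M | run made earlier |  |
| north-east | 0.20 M (fed, over 8.00 min) | 0.160 M | all but starting material at the start; starting material goes in evenly over 8.00 min, the run ends at 8.0 min | 8.0 min |
| south | 0.20 M | 0.160 M (fed, over 8.00 min) | all but partner at the start; partner goes in evenly over 8.00 min, the run ends at 8.0 min | 8.0 min |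
| south-west | 0.20 M | 0.160 M | one stirred flow tank at steady state, fed with the mixture as stated, mean residence time 8.0 min |  |
| north | 0.20 M | 0.160 M | a closed flask charged with all of it at once and left for 8.0 min | 8.0 min |

spring run (percent of the starting material charged)

| time / min | bis adduct / % |
|---|---|
| 0.667 | 0.1 |
| 1.00 | 3.0 |
| 1.33 | 3.6 |
| 2.50 | 11.5 |
| 3.00 | 13.4 |
| 5.00 | 19.4 |
| 8.00 | 25.9 |

winter run (percent of the starting material charged)

| time / s | bis adduct / % |
|---|---|
| 10.0 | 0.2 |
| 15.0 | 1.6 |
| 25.0 | 0.8 |
| 40.0 | 3.1 |
| 60.0 | 5.7 |
| 80.0 | 8.2 |
| 90.0 | 8.9 |

(standard deviation of a reading: 1 percentage point)

- the stated concentrations are those of everything mixed, before any reaction; amounts are the same in each set-up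
- the feed brings no volume worth counting
- the earlier runs were made in a closed, stirred flask

* the set-up with the highest amount of bis adduct at the outlet or at the end, in percent of the starting material put in ("none" if the first two lie within 2 percentage points) (north-east / south / south-west / north / none)
* amount of bis adduct at the outlet or at the end, in percent of the starting material put in, north-east
* amount of bis adduct at the outlet or at the end, in percent of the starting material put in, south
* amount of bis adduct at the outlet or at the end, in percent of the starting material put in, south-west
* amount of bis adduct at the outlet or at the end, in percent of the starting material put in, north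

I write y for bis adduct as a fraction of the starting material charged. The spring run has the charges of the north flask and reads 25.9% at 8.00 min. The bench rule for the south flask says that partner fed evenly stands on average at half its charge, so south gets half that reading, 12.9%.

But the rule assumes a closed flask that keeps its partner, and the ratio times the reading puts 0.647 of the partner charge of the spring flask into the bis adduct read there, which I take as my estimate of the spent partner, counting partner in the bis adduct and nothing else. So I count a partner clock: minutes weighted by the fraction of the partner charge present. With that estimate and partner falling in a straight line, I reckon that the spring flask has run 5.41 min of clock. That gives 0.0479 min⁻¹, the gain in y per clock minute, which I take as constant.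

In the south flask I take y to grow as time squared, so the partner counted as spent, again that in the bis adduct, averages a third of its final value. The clock is then half the dosing time, less a third of the dosing time times the ratio times y. I put each answer back in:

Round one: from 12.9%, clock 3.14 min, y = 15.0%

Round two: from 15.0%, clock 3.00 min, y = 14.4%

I commit to 14.4% for south.

The forecast gives 16.8% for north-east, 16.3% for south, which is above mine, 18.3% for south-west and 26% for north, and concludes: “The batch flask wins.”

The simulation gives 17.6% for north-east, 13.8% for south, 18.6% for south-west and 24.6% for north, so the best is north.

    starting material + partner → mono adduct + by-product (k = 0.0190 M⁻¹ s⁻¹)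
    partner + mono adduct → bis adduct + by-product (k = 0.0520 M⁻¹ s⁻¹)
    partner + bis adduct → tris adduct + by-product (k = 9.80 × 10⁻⁴ M⁻¹ s⁻¹)
    partner + tris adduct → tetra adduct + by-product (k = 0.00980 M⁻¹ s⁻¹)

South lies 0.60 percentage points below my figure. The neighbouring flask is south with 0.080 M of starting material, so its ratio is 1.00. With the same gain per clock minute, 0.0479 min⁻¹, the first round from 12.9% gives 17.5% and the second gives 16.9%. The neighbour does rise above south, but it reaches 22.3%, which is 5.4 points above my figure. At its end that neighbour holds 57.0% starting material and 20.5% mono adduct.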